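**Retrosynthetic overview**
1. Target ⇐ bicyclic epoxy ketone 22, by C3 ketone reduction, acetate opening of the 4,18-epoxide, C3 acetylation and desilylation.
2. 22 ⇐ acyclic vinyl ketone/phosphonoacetate 19 in one flask: ring-closing metathesis closes the 14-membered ring (C1=C2), then intramolecular Michael addition (C15–C1) closes the lactone and olefination with formaldehyde gives the exocyclic methylene.
3. 19 ⇐ enal 11, by Brown syn-alkoxyallylboration (C13, C14), esterification and oxidation-state changes.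
4. 11 ⇐ nerol (C6–C13, both ring olefin geometries) + methallyl alcohol dianion (C3–C5, C18); Sharpless epoxidation (C4), vinyl Grignard (C2), SeO2 oxidation (C13).
5. Ring order: carbocycle first, γ-lactone second, both in step 13.

Assumption: cembrane-type locants are used (C1 = ring carbon bonded to the lactone α-carbon C15; C3 = CH–OAc; C4 = C(OH) carrying C18H2OAc; C7=C8 and C11=C12 = ring olefins; C13 = CH–OH; C14 = lactone CH–O; C17 = exocyclic CH2). The given SMILES then reads (1R,3S,4S,13R,14R,7Z,11E), and that isomer is made.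

**Step 1**
Reactants: 1 nerol
Product: 2 neryl bromide
Conditions: PBr3, pyridine (cat.), Et2O, −10 °C
Reagents that add atoms: phosphorus tribromide, BrP(Br)Br
Why: PBr3 bromination of the primary allylic alcohol (SN2-type) at low temperature keeps the Z olefin and avoids allylic transposition.

**Step 2**
Reactants: 3 methallyl alcohol; 2 neryl bromide
Product: 5 (5Z)-6,10-dimethyl-2-methylideneundeca-5,9-dien-1-ol, via dilithio methallyl alcohol 4 (not isolated)
Conditions: 3, n-BuLi (2.1 equiv), TMEDA, Et2O, 0 °C → rt; then 2, THF, −78 → 0 °C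
Reagents that add atoms: none
Why: C-alkylation of the symmetric 2-(lithiomethyl)allyl alkoxide dianion by the primary allylic bromide (allyl dianion alkylation, SN2) adds C3, C4, C5 and C18 in one step and leaves the Z olefin untouched.

**Step 3**
Reactants: 5 (5Z)-6,10-dimethyl-2-methylideneundeca-5,9-dien-1-ol
Product: 6 [(2R)-2-[(3Z)-4,8-dimethylnona-3,7-dien-1-yl]oxiran-2-yl]methanol
Conditions: Ti(OiPr)4 (10 mol%), D-(−)-diethyl tartrate (12 mol%), t-BuOOH, 4 Å molecular sieves, CH2Cl2, −20 °C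
Reagents that add atoms: tert-butyl hydroperoxide, CC(C)(C)OO
Why: Sharpless asymmetric epoxidation reacts only at the allylic-alcohol olefin, and D-(−)-tartrate delivers oxygen to the face that gives the (R)-epoxide, which fixes C4 because the C4–O bond is never broken afterwards.

**Step 4**
Reactants: 6 [(2R)-2-[(3Z)-4,8-dimethylnona-3,7-dien-1-yl]oxiran-2-yl]methanol
Product: 7 (2S)-2-[(3Z)-4,8-dimethylnona-3,7-dien-1-yl]oxirane-2-carbaldehyde
Conditions: Dess–Martin periodinane, NaHCO3, CH2Cl2, 0 °C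
Reagents that add atoms: none
Why: Buffered Dess–Martin oxidation gives the epoxy aldehyde, which has no α-hydrogen and so cannot epimerise at C4.

**Step 5**
Reactants: 7 (2S)-2-[(3Z)-4,8-dimethylnona-3,7-dien-1-yl]oxirane-2-carbaldehyde
Product: 9 triethyl({1-[(2S)-2-[(3Z)-4,8-dimethylnona-3,7-dien-1-yl]oxiran-2-yl]prop-2-en-1-yl}oxy)silane, via bromomagnesium alkoxide 8 (not isolated)
Conditions: CH2=CHMgBr, THF, −78 °C; then Et3SiCl, imidazole, DMF, 0 °C → rt
Reagents that add atoms: vinylmagnesium bromide, C=C[Mg]Br; chlorotriethylsilane, CC[Si](Cl)(CC)CC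
Why: Grignard 1,2-addition to the aldehyde followed by O-silylation in the same flask; the C3 configuration is irrelevant because C3 becomes a ketone in step 12.

**Step 6**
Reactants: 9 triethyl({1-[(2S)-2-[(3Z)-4,8-dimethylnona-3,7-dien-1-yl]oxiran-2-yl]prop-2-en-1-yl}oxy)silane
Product: 11 (2E,6Z)-2,6-dimethyl-9-{(2S)-2-[1-(triethylsilyloxy)prop-2-en-1-yl]oxiran-2-yl}nona-2,6-dienal, via C13 allylic alcohol 10 (not isolated)
Conditions: SeO2 (0.5 equiv), t-BuOOH, CH2Cl2, 0 °C → rt; then MnO2, CH2Cl2, rt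
Reagents that add atoms: tert-butyl hydroperoxide, CC(C)(C)OO
Why: SeO2/t-BuOOH allylic oxidation (ene reaction then [2,3]-sigmatropic shift) selects the (E)-methyl of the terminal isopropylidene group, and MnO2 allylic oxidation then gives the (E)-enal, which sets the 11E olefin.

**Step 7**
Reactants: 11 (2E,6Z)-2,6-dimethyl-9-{(2S)-2-[1-(triethylsilyloxy)prop-2-en-1-yl]oxiran-2-yl}nona-2,6-dienal; 12 allyl 4-methoxybenzyl ether
Product: 14 (3R,4R,5E,9Z)-3-(4-methoxybenzyloxy)-5,9-dimethyl-12-{(2S)-2-[1-(triethylsilyloxy)prop-2-en-1-yl]oxiran-2-yl}dodeca-1,5,9-trien-4-ol, via PMB-oxyallyl diisopinocampheylborane 13 (not isolated)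
Conditions: 12, sec-BuLi, THF, −78 °C; (−)-Ipc2BOMe; BF3·OEt2; then 11, −78 °C; NaOH, H2O2, 0 °C → rt
Reagents that add atoms: none
Why: Brown (Z)-γ-alkoxyallylboration through a closed chair (Zimmerman–Traxler) transition state gives the syn 1,2-diol monoether, and the isopinocampheyl groups derived from (+)-α-pinene direct attack to the Si face of the enal, which sets 13R and 14R.

**Step 8**
Reactants: 14 (3R,4R,5E,9Z)-3-(4-methoxybenzyloxy)-5,9-dimethyl-12-{(2S)-2-[1-(triethylsilyloxy)prop-2-en-1-yl]oxiran-2-yl}dodeca-1,5,9-trien-4-ol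
Product: 15 tert-butyldimethylsilyl ether of 14 at C13
Conditions: TBSOTf, 2,6-lutidine, CH2Cl2, −78 °C
Reagents that add atoms: tert-butyldimethylsilyl trifluoromethanesulfonate, CC(C)(C)[Si](C)(C)OS(=O)(=O)C(F)(F)F
Why: Silylation of the C13 hydroxyl (silyl ether formation) at −78 °C with base present spares the epoxide and keeps C13–OH masked until the last step.

**Step 9**
Reactants: 15 tert-butyldimethylsilyl ether of 14 at C13
Product: 16 (3R,4R,5E,9Z)-4-(tert-butyldimethylsilyloxy)-5,9-dimethyl-12-{(2S)-2-[1-(triethylsilyloxy)prop-2-en-1-yl]oxiran-2-yl}dodeca-1,5,9-trien-3-ol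
Conditions: DDQ, CH2Cl2/pH 7 buffer, 0 °C
Reagents that add atoms: none
Why: Oxidative cleavage of the 4-methoxybenzyl ether by DDQ frees the C14 hydroxyl under neutral conditions that leave both silyl ethers, the epoxide and the olefins alone.

**Step 10**
Reactants: 16 (3R,4R,5E,9Z)-4-(tert-butyldimethylsilyloxy)-5,9-dimethyl-12-{(2S)-2-[1-(triethylsilyloxy)prop-2-en-1-yl]oxiran-2-yl}dodeca-1,5,9-trien-3-ol
Product: 17 diethylphosphonoacetate ester of 16 at C14
Conditions: (EtO)2P(O)CH2CO2H, DCC, DMAP (cat.), CH2Cl2, 0 °C → rt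
Reagents that add atoms: diethylphosphonoacetic acid, CCOP(=O)(CC(=O)O)OCC
Why: Steglich esterification places the future C15/C16 unit on the C14 oxygen, the only free hydroxyl.

**Step 11**
Reactants: 17 diethylphosphonoacetate ester of 16 at C14
Product: 18 C3 alcohol (triethylsilyl group of 17 removed)
Conditions: HF·pyridine, pyridine, THF, 0 °C
Reagents that add atoms: none
Why: Buffered HF·pyridine removes the triethylsilyl ether much faster than the hindered tert-butyldimethylsilyl ether (selective desilylation) and does not open the epoxide or the ester.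

**Step 12**
Reactants: 18 C3 alcohol
Product: 19 (3R,4R,5E,9Z)-4-(tert-butyldimethylsilyloxy)-5,9-dimethyl-12-[(2S)-2-(prop-2-enoyl)oxiran-2-yl]dodeca-1,5,9-trien-3-yl 2-(diethoxyphosphoryl)acetate
Conditions: Dess–Martin periodinane, NaHCO3, CH2Cl2, 0 °C → rt
Reagents that add atoms: none
Why: Dess–Martin oxidation of the allylic alcohol gives the vinyl ketone under neutral conditions; it is used directly.

**Step 13**
Reactants: 19 (3R,4R,5E,9Z)-4-(tert-butyldimethylsilyloxy)-5,9-dimethyl-12-[(2S)-2-(prop-2-enoyl)oxiran-2-yl]dodeca-1,5,9-trien-3-yl 2-(diethoxyphosphoryl)acetate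
Product: 22 (1R,4S,13R,14R,7Z,11E)-4,18-epoxy-3-oxo-13-(tert-butyldimethylsilyloxy)cembra-7,11,15(17)-trien-16,14-olide, via macrocyclic enone 20 (not isolated), via phosphono lactone 21 (not isolated)
Conditions: second-generation Hoveyda–Grubbs catalyst RuCl2(H2IMes)(=CH-C6H4-2-OiPr) (15 mol%), toluene (1 mM), 80 °C; then KOtBu (1.2 equiv), THF, 0 °C; then (CH2O)n, 0 °C → rt
Reagents that add atoms: formaldehyde (as paraformaldehyde), C=O
Why: Proposed new method: one-flask merger of an enone-forming macrocyclic ring-closing metathesis (the ruthenium carbene loads on the allylic-ester vinyl group and closes onto the vinyl ketone to the E-enone while the trisubstituted olefins stay inert) with a telescoped intramolecular Michael/olefination, in which the phosphonate anion adds 5-exo to C1 from the face of the C14 oxygen with C14–H eclipsing the enone and the C13 chain turned away, giving the trans-fused lactone (1S), and Horner–Wadsworth–Emmons reaction of the resulting phosphonate anion with formaldehyde installs the exocyclic methylene; the closest known reaction types are macrocyclic enone RCM and the telescoped intramolecular Michael/olefination (TIMO) synthesis of α-methylene-γ-butyrolactones.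

**Step 14**
Reactants: 22 (1R,4S,13R,14R,7Z,11E)-4,18-epoxy-3-oxo-13-(tert-butyldimethylsilyloxy)cembra-7,11,15(17)-trien-16,14-olide
Product: 23 (1R,3S,4S,13R,14R,7Z,11E)-4,18-epoxy-3-hydroxy-13-(tert-butyldimethylsilyloxy)cembra-7,11,15(17)-trien-16,14-olide
Conditions: (R)-2-methyl-CBS-oxazaborolidine, catecholborane, toluene, −78 °C
Reagents that add atoms: none
Why: Corey–Bakshi–Shibata reduction under reagent control, with the quaternary epoxide carbon as the large group and C2H2 as the small group, so the (R)-catalyst gives the (3S)-alcohol, while catecholborane at −78 °C leaves the α-methylene lactone and olefins alone.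

**Step 15**
Reactants: 23 (1R,3S,4S,13R,14R,7Z,11E)-4,18-epoxy-3-hydroxy-13-(tert-butyldimethylsilyloxy)cembra-7,11,15(17)-trien-16,14-olide
Product: 25 13-O-(tert-butyldimethylsilyl) derivative of the target, via 18-acetoxy-3,4-diol 24 (not isolated)
Conditions: Ti(OiPr)4, AcOH, CH2Cl2, rt; then Ac2O, pyridine, DMAP (cat.), 0 °C → rt
Reagents that add atoms: acetic acid, CC(=O)O; acetic anhydride, CC(=O)OC(C)=O
Why: Ti(OiPr)4-mediated opening of the 2,3-epoxy alcohol by acetate at the distal primary carbon C18 (Sharpless regioselective epoxy alcohol opening; the C4–O bond is untouched, so C4 stays S), then acetylation of the secondary C3 hydroxyl, which the tertiary C4 hydroxyl and the silylated C13 oxygen do not undergo.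

**Step 16**
Reactants: 25 13-O-(tert-butyldimethylsilyl) derivative of the target
Product: 26 target
Conditions: HF·pyridine, THF, 0 °C → rt
Reagents that add atoms: none
Why: Fluoride cleavage of the silyl ether (desilylation) under mildly acidic conditions that do not move the acetates or add to the α-methylene lactone.

**Compound list**
1 | nerol, (2Z)-3,7-dimethylocta-2,6-dien-1-ol | OC/C=C(/C)CCC=C(C)C | starting material
2 | neryl bromide, (2Z)-1-bromo-3,7-dimethylocta-2,6-diene | BrC/C=C(/C)CCC=C(C)C | intermediate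
3 | methallyl alcohol, 2-methylprop-2-en-1-ol | C=C(C)CO | starting material
4 | dilithio methallyl alcohol, lithium 2-(lithiomethyl)prop-2-en-1-olate | [Li]CC(=C)CO[Li] | intermediate (not isolated)
5 | (5Z)-6,10-dimethyl-2-methylideneundeca-5,9-dien-1-ol | C=C(CO)CC/C=C(/C)CCC=C(C)C | intermediate
6 | [(2R)-2-[(3Z)-4,8-dimethylnona-3,7-dien-1-yl]oxiran-2-yl]methanol | OC[C@@]1(CO1)CC/C=C(/C)CCC=C(C)C | intermediate
7 | (2S)-2-[(3Z)-4,8-dimethylnona-3,7-dien-1-yl]oxirane-2-carbaldehyde | O=C[C@@]1(CO1)CC/C=C(/C)CCC=C(C)C | intermediate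
8 | bromomagnesium 1-[(2S)-2-[(3Z)-4,8-dimethylnona-3,7-dien-1-yl]oxiran-2-yl]prop-2-en-1-olate (both C3 epimers) | C=CC(O[Mg]Br)[C@@]1(CO1)CC/C=C(/C)CCC=C(C)C | intermediate (not isolated)
9 | triethyl({1-[(2S)-2-[(3Z)-4,8-dimethylnona-3,7-dien-1-yl]oxiran-2-yl]prop-2-en-1-yl}oxy)silane (both C3 epimers) | C=CC(O[Si](CC)(CC)CC)[C@@]1(CO1)CC/C=C(/C)CCC=C(C)C | intermediate
10 | (2E,6Z)-2,6-dimethyl-9-{(2S)-2-[1-(triethylsilyloxy)prop-2-en-1-yl]oxiran-2-yl}nona-2,6-dien-1-ol | C=CC(O[Si](CC)(CC)CC)[C@@]1(CO1)CC/C=C(/C)CC/C=C(\C)CO | intermediate (not isolated)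
11 | (2E,6Z)-2,6-dimethyl-9-{(2S)-2-[1-(triethylsilyloxy)prop-2-en-1-yl]oxiran-2-yl}nona-2,6-dienal | C=CC(O[Si](CC)(CC)CC)[C@@]1(CO1)CC/C=C(/C)CC/C=C(\C)C=O | intermediate
12 | allyl 4-methoxybenzyl ether | C=CCOCc1ccc(OC)cc1 | starting material
13 | [(2Z)-3-(4-methoxybenzyloxy)prop-2-en-1-yl]diisopinocampheylborane (isopinocampheyl groups from (+)-α-pinene) | COc1ccc(CO/C=C\CB([C@@H]2C[C@@H]3C[C@H]([C@H]2C)C3(C)C)[C@@H]2C[C@@H]3C[C@H]([C@H]2C)C3(C)C)cc1 | intermediate (not isolated)
14 | (3R,4R,5E,9Z)-3-(4-methoxybenzyloxy)-5,9-dimethyl-12-{(2S)-2-[1-(triethylsilyloxy)prop-2-en-1-yl]oxiran-2-yl}dodeca-1,5,9-trien-4-ol (13R,14R in cembrane locants) | C=CC(O[Si](CC)(CC)CC)[C@@]1(CO1)CC/C=C(/C)CC/C=C(\C)[C@@H](O)[C@H](OCc1ccc(OC)cc1)C=C | intermediate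
15 | tert-butyldimethylsilyl ether of 14 at the C4 hydroxyl of the dodecatriene chain (C13) | C=CC(O[Si](CC)(CC)CC)[C@@]1(CO1)CC/C=C(/C)CC/C=C(\C)[C@@H](O[Si](C)(C)C(C)(C)C)[C@H](OCc1ccc(OC)cc1)C=C | intermediate
16 | (3R,4R,5E,9Z)-4-(tert-butyldimethylsilyloxy)-5,9-dimethyl-12-{(2S)-2-[1-(triethylsilyloxy)prop-2-en-1-yl]oxiran-2-yl}dodeca-1,5,9-trien-3-ol | C=CC(O[Si](CC)(CC)CC)[C@@]1(CO1)CC/C=C(/C)CC/C=C(\C)[C@@H](O[Si](C)(C)C(C)(C)C)[C@H](O)C=C | intermediate
17 | (3R,4R,5E,9Z)-4-(tert-butyldimethylsilyloxy)-5,9-dimethyl-12-{(2S)-2-[1-(triethylsilyloxy)prop-2-en-1-yl]oxiran-2-yl}dodeca-1,5,9-trien-3-yl 2-(diethoxyphosphoryl)acetate | C=CC(O[Si](CC)(CC)CC)[C@@]1(CO1)CC/C=C(/C)CC/C=C(\C)[C@@H](O[Si](C)(C)C(C)(C)C)[C@H](OC(=O)CP(=O)(OCC)OCC)C=C | intermediate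
18 | (3R,4R,5E,9Z)-4-(tert-butyldimethylsilyloxy)-12-[(2S)-2-(1-hydroxyprop-2-en-1-yl)oxiran-2-yl]-5,9-dimethyldodeca-1,5,9-trien-3-yl 2-(diethoxyphosphoryl)acetate | C=CC(O)[C@@]1(CO1)CC/C=C(/C)CC/C=C(\C)[C@@H](O[Si](C)(C)C(C)(C)C)[C@H](OC(=O)CP(=O)(OCC)OCC)C=C | intermediate
19 | (3R,4R,5E,9Z)-4-(tert-butyldimethylsilyloxy)-5,9-dimethyl-12-[(2S)-2-(prop-2-enoyl)oxiran-2-yl]dodeca-1,5,9-trien-3-yl 2-(diethoxyphosphoryl)acetate | C=CC(=O)[C@@]1(CO1)CC/C=C(/C)CC/C=C(\C)[C@@H](O[Si](C)(C)C(C)(C)C)[C@H](OC(=O)CP(=O)(OCC)OCC)C=C | intermediate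
20 | (4S,13R,14R,1E,7Z,11E)-14-(diethylphosphonoacetoxy)-4,18-epoxy-13-(tert-butyldimethylsilyloxy)-15,16,17-trinorcembra-1,7,11-trien-3-one | CCOP(=O)(OCC)CC(=O)O[C@@H]1/C=C/C(=O)[C@@]2(CO2)CC/C=C(/C)CC/C=C(\C)[C@H]1O[Si](C)(C)C(C)(C)C | intermediate (not isolated)
21 | (1S,4S,13R,14R,7Z,11E)-15-(diethoxyphosphoryl)-4,18-epoxy-3-oxo-13-(tert-butyldimethylsilyloxy)-17-norcembra-7,11-dien-16,14-olide (C15 epimers) | CCOP(=O)(OCC)C1C(=O)O[C@@H]2[C@@H]1CC(=O)[C@@]3(CO3)CC/C=C(/C)CC/C=C(\C)[C@H]2O[Si](C)(C)C(C)(C)C | intermediate (not isolated)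
22 | (1R,4S,13R,14R,7Z,11E)-4,18-epoxy-3-oxo-13-(tert-butyldimethylsilyloxy)cembra-7,11,15(17)-trien-16,14-olide | C=C1C(=O)O[C@@H]2[C@@H]1CC(=O)[C@@]3(CO3)CC/C=C(/C)CC/C=C(\C)[C@H]2O[Si](C)(C)C(C)(C)C | intermediate
23 | (1R,3S,4S,13R,14R,7Z,11E)-4,18-epoxy-3-hydroxy-13-(tert-butyldimethylsilyloxy)cembra-7,11,15(17)-trien-16,14-olide | C=C1C(=O)O[C@@H]2[C@@H]1C[C@H](O)[C@@]3(CO3)CC/C=C(/C)CC/C=C(\C)[C@H]2O[Si](C)(C)C(C)(C)C | intermediate
24 | (1R,3S,4S,13R,14R,7Z,11E)-18-acetoxy-3,4-dihydroxy-13-(tert-butyldimethylsilyloxy)cembra-7,11,15(17)-trien-16,14-olide | C=C1C(=O)O[C@@H]2[C@@H]1C[C@H](O)[C@@](O)(COC(C)=O)CC/C=C(/C)CC/C=C(\C)[C@H]2O[Si](C)(C)C(C)(C)C | intermediate (not isolated)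
25 | 13-O-(tert-butyldimethylsilyl) derivative of the target | C=C1C(=O)O[C@@H]2[C@@H]1C[C@H](OC(C)=O)[C@@](O)(COC(C)=O)CC/C=C(/C)CC/C=C(\C)[C@H]2O[Si](C)(C)C(C)(C)C | intermediate
26 | (1R,3S,4S,13R,14R,7Z,11E)-3,18-diacetoxy-4,13-dihydroxycembra-7,11,15(17)-trien-16,14-olide | C=C1C(=O)O[C@@H]2[C@@H]1C[C@H](OC(C)=O)[C@@](O)(COC(C)=O)CC/C=C(/C)CC/C=C(\C)[C@H]2O | target

**Totals**
Total step count: 16. Longest linear sequence: 16 steps (nerol to the target).

**Three steps most likely to fail**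

Step 13. The ruthenium carbene may load on the ketone side and close onto the C7=C8 olefin to give a cyclohexenone, or the substrate may oligomerise; the Michael step also needs the E-enone. The fallback sets out from 17 and separates the two ring closures. Ring-closing metathesis of the two allylic olefins of 17 with the second-generation Grubbs catalyst RuCl2(H2IMes)(PCy3)(=CHPh) in CH2Cl2 at 40 °C (1 mM) gives the macrocyclic C3 triethylsilyl ether F1. Buffered HF·pyridine then gives the macrocyclic allylic alcohol F2, and Dess–Martin oxidation gives enone 20 as an isolated compound. KOtBu followed by paraformaldehyde converts 20 into 22, where the route is rejoined.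

Step 7. sec-BuLi may deprotonate 12 at the benzylic instead of the allylic position, and residual BF3 can attack the 2,2-disubstituted epoxide of 11. The fallback sets out from 11 and makes the same borane without organolithium or BF3. 4-Methoxybenzyl propa-1,2-dienyl ether F3 (from base isomerisation of the corresponding propargyl ether) is hydroborated at its terminal double bond with (−)-Ipc2BH at −25 °C. This gives the (Z)-γ-alkoxyallylborane 13 directly; addition to 11 and oxidative work-up give 14, where the route is rejoined.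

Step 14. The catalyst-controlled reduction may be mismatched with the macrocycle, or the epoxide oxygen may override the steric bias. The fallback sets out from 22 and relies on substrate control followed by inversion. Luche reduction (NaBH4, CeCl3·7H2O, MeOH, −78 °C) is run first. If it gives the (3R)-epoxy alcohol F4, Mitsunobu reaction with acetic acid (PPh3, DIAD, toluene) inverts C3 and gives the (3S)-acetoxy epoxide F5 directly. Opening of the epoxide at the primary carbon C18 with CsOAc and AcOH in DMF at 60 °C then gives 25, where the route is rejoined.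

**Further compounds**
F1 | step 13 | (4S,13R,14R,1E,7Z,11E)-14-(diethylphosphonoacetoxy)-4,18-epoxy-3-(triethylsilyloxy)-13-(tert-butyldimethylsilyloxy)-15,16,17-trinorcembra-1,7,11-triene (C3 epimers) | CCOP(=O)(OCC)CC(=O)O[C@@H]1/C=C/C(O[Si](CC)(CC)CC)[C@@]2(CO2)CC/C=C(/C)CC/C=C(\C)[C@H]1O[Si](C)(C)C(C)(C)C
F2 | step 13 | (4S,13R,14R,1E,7Z,11E)-14-(diethylphosphonoacetoxy)-4,18-epoxy-13-(tert-butyldimethylsilyloxy)-15,16,17-trinorcembra-1,7,11-trien-3-ol (C3 epimers) | CCOP(=O)(OCC)CC(=O)O[C@@H]1/C=C/C(O)[C@@]2(CO2)CC/C=C(/C)CC/C=C(\C)[C@H]1O[Si](C)(C)C(C)(C)C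
F3 | step 7 | 1-methoxy-4-[(propa-1,2-dien-1-yloxy)methyl]benzene | C=C=COCc1ccc(OC)cc1
F4 | step 14 | (1R,3R,4S,13R,14R,7Z,11E)-4,18-epoxy-3-hydroxy-13-(tert-butyldimethylsilyloxy)cembra-7,11,15(17)-trien-16,14-olide | C=C1C(=O)O[C@@H]2[C@@H]1C[C@@H](O)[C@@]3(CO3)CC/C=C(/C)CC/C=C(\C)[C@H]2O[Si](C)(C)C(C)(C)C
F5 | step 14 | (1R,3S,4S,13R,14R,7Z,11E)-3-acetoxy-4,18-epoxy-13-(tert-butyldimethylsilyloxy)cembra-7,11,15(17)-trien-16,14-olide | C=C1C(=O)O[C@@H]2[C@@H]1C[C@H](OC(C)=O)[C@@]3(CO3)CC/C=C(/C)CC/C=C(\C)[C@H]2O[Si](C)(C)C(C)(C)C
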